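**Strategy.** Everything rests on the C3–C4 bond of the ten-membered carbocycle (C1–C10), which is closed last by an intramolecular Nozaki–Hiyama–Kishi reaction. The step exploits the C3 ketone standing next to the (Z)-C4=C5 alkene. A (Z)-C4 vinyl iodide adds to a C3 aldehyde with retention of geometry, and the cis-fused C6/C7 α-methylene-γ-lactone acts as a hinge that holds both arms on one face. The precursor is an open-chain iodo aldehyde that already carries the lactone, the C8 ester and all stereocentres. C10 is bought as (R)-linalool, C8 is set by catalysis, and C6 and C7 are relayed from C8 in one indium-mediated allylation–lactonisation.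

Key step: step 13

Assumption: atoms carry germacranolide numbers (ring C1–C10, C3 ketone, C4=C5, C6–O lactone, C8–O ester, C10 carbinol, C11–C13 methylene-lactone carbons, C14 methyl, C15 CH2OH); the γ-hydroxy enone is treated as the drawn open keto form although it may equilibrate with its 3,10-hemiketal; (R)-linalool and (R)-2-methylbutanoic acid are bought enantiopure.

**Step 1**
Reactants: 1 (R)-linalool
Product: 2 (R)-linalool triethylsilyl ether
Conditions: TESOTf, 2,6-lutidine, CH2Cl2, −78 to 0 °C
Reagents that add atoms: triethylsilyl triflate CC[Si](CC)(CC)OS(=O)(=O)C(F)(F)F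
Why: Silyl ether protection with a silyl triflate and a hindered base silylates the tertiary allylic alcohol without ionising it, so C10 (bought stereocentre) is untouched and cannot later form a lactol with C3.

**Step 2**
Reactants: 2 (R)-linalool triethylsilyl ether
Product: 4 (3R)-3,7-dimethyl-3-(triethylsilyloxy)oct-6-en-1-ol, via B-alkyl-9-BBN adduct 3 (not isolated)
Conditions: 9-BBN, THF, 0 °C to rt; then H2O2, aq NaOH, 0 °C
Reagents that add atoms: 9-BBN (boron unit of 3) B1C2CCCC1CCC2; hydrogen peroxide OO
Why: In this hydroboration–oxidation 9-BBN adds to the monosubstituted vinyl group much faster than to the trisubstituted alkene and places boron on the terminal carbon C8, which oxidation turns into the primary alcohol.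

**Step 3**
Reactants: 4 (3R)-3,7-dimethyl-3-(triethylsilyloxy)oct-6-en-1-ol
Product: 5 (3R)-3,7-dimethyl-3-(triethylsilyloxy)oct-6-enal
Conditions: Dess–Martin periodinane, NaHCO3, CH2Cl2, 0 °C to rt
Reagents that add atoms: none
Why: The buffered Dess–Martin oxidation stops at the C8 aldehyde and leaves the silyl ether and the alkene alone.

**Step 4**
Reactants: 5 (3R)-3,7-dimethyl-3-(triethylsilyloxy)oct-6-enal; 6 methyl propiolate
Product: 7 methyl (4R,6R)-4-hydroxy-6,10-dimethyl-6-(triethylsilyloxy)undec-9-en-2-ynoate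
Conditions: (S,S)-ProPhenol (cat.), Me2Zn, Ph3P=O (cat.), toluene, 4 °C; aq NH4Cl
Reagents that add atoms: none
Why: In this zinc–ProPhenol-catalysed asymmetric alkynylation the dinuclear zinc catalyst delivers the zinc propiolate to the Si face of the aldehyde and sets C8 (R) under reagent control, independent of the remote C10 centre.

**Step 5**
Reactants: 7 methyl (4R,6R)-4-hydroxy-6,10-dimethyl-6-(triethylsilyloxy)undec-9-en-2-ynoate
Product: 9 methyl (2E,4R,6R)-4-hydroxy-2-(hydroxymethyl)-6,10-dimethyl-6-(triethylsilyloxy)undeca-2,9-dienoate, via cyclic sodium vinylalanate 8 (not isolated)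
Conditions: Red-Al, THF, −72 °C; then monomeric CH2O in THF, −72 to 0 °C; aq Rochelle salt
Reagents that add atoms: sodium bis(2-methoxyethoxy)aluminium hydride (aluminium unit of 8) [Na+].[AlH2-](OCCOC)OCCOC; formaldehyde C=O
Why: Hydroxyl-directed trans-hydroalumination of the γ-hydroxy ynoate puts hydride on C7 and aluminium on C11 in a five-membered alkoxyalanate, and hydroxymethylation of the vinylalanate with retention places C13 cis to C8, so the ester stands trans to O8 and cannot lactonise onto it.

**Step 6**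
Reactants: 9 methyl (2E,4R,6R)-4-hydroxy-2-(hydroxymethyl)-6,10-dimethyl-6-(triethylsilyloxy)undeca-2,9-dienoate
Product: 10 methyl (2Z,4R,6R)-2-(bromomethyl)-4-hydroxy-6,10-dimethyl-6-(triethylsilyloxy)undeca-2,9-dienoate
Conditions: CBr4 (1 equiv), PPh3 (1 equiv), CH2Cl2, −20 °C
Reagents that add atoms: carbon tetrabromide BrC(Br)(Br)Br
Why: In the Appel reaction one equivalent of reagent at low temperature takes the unhindered primary allylic alcohol at C13 ahead of the secondary C8 alcohol.

**Step 7**
Reactants: 10 methyl (2Z,4R,6R)-2-(bromomethyl)-4-hydroxy-6,10-dimethyl-6-(triethylsilyloxy)undeca-2,9-dienoate; 11 (R)-2-methylbutanoic acid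
Product: 12 methyl (2Z,4R,6R)-2-(bromomethyl)-6,10-dimethyl-4-[(2R)-2-methylbutanoyloxy]-6-(triethylsilyloxy)undeca-2,9-dienoate
Conditions: DCC, DMAP (cat.), CH2Cl2, 0 °C
Reagents that add atoms: none
Why: The Steglich esterification acylates O8 without touching the C8–O bond or the α-centre of the acid, so both configurations are kept and the final ester is in place early.

**Step 8**
Reactants: 13 but-2-yne-1,4-diol
Product: 14 4-(tert-butyldimethylsilyloxy)but-2-yn-1-ol
Conditions: NaH (1 equiv), THF, 0 °C; TBSCl (1 equiv)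
Reagents that add atoms: tert-butyldimethylsilyl chloride CC(C)(C)[Si](C)(C)Cl
Why: Monosilylation through the sparingly soluble monosodium alkoxide differentiates the two ends of the symmetric diol.

**Step 9**
Reactants: 14 4-(tert-butyldimethylsilyloxy)but-2-yn-1-ol
Product: 16 (Z)-4-(tert-butyldimethylsilyloxy)-3-iodobut-2-en-1-ol, via cyclic sodium vinylalanate 15 (not isolated)
Conditions: Red-Al, THF, 0 °C; then I2, −78 °C
Reagents that add atoms: sodium bis(2-methoxyethoxy)aluminium hydride (aluminium unit of 15) [Na+].[AlH2-](OCCOC)OCCOC; iodine II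
Why: Alkoxide-directed trans-hydroalumination followed by iodination with retention puts H on C5 and iodine on C4 cis to the C6 carbon, which is the ring geometry of C4=C5 in the target.

**Step 10**
Reactants: 16 (Z)-4-(tert-butyldimethylsilyloxy)-3-iodobut-2-en-1-ol
Product: 17 (Z)-4-(tert-butyldimethylsilyloxy)-3-iodobut-2-enal
Conditions: activated MnO2, CH2Cl2, rt
Reagents that add atoms: none
Why: Neutral allylic oxidation with manganese dioxide gives the C6 enal without isomerising the (Z)-iodoalkene.

**Step 11**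
Reactants: 12 methyl (2Z,4R,6R)-2-(bromomethyl)-6,10-dimethyl-4-[(2R)-2-methylbutanoyloxy]-6-(triethylsilyloxy)undeca-2,9-dienoate; 17 (Z)-4-(tert-butyldimethylsilyloxy)-3-iodobut-2-enal
Product: 19 cis-lactone vinyl iodide (6R,7R,8R,10R,2'R), via open hydroxy ester 18 (not isolated)
Conditions: In powder, THF/H2O 1:1, rt; then PPTS (cat.), CH2Cl2, rt
Reagents that add atoms: none
Why: In this Barbier-type 2-(methoxycarbonyl)allylation (Dreiding–Schmidt lactone synthesis) the allylindium reacts at C7 through a closed chair with C8 cis to the CH2In arm, which gives the 6,7-syn adduct and hence the cis-lactone, while allylic 1,3-strain turns H8 towards C13 so that the aldehyde attacks C7 anti to the C9 chain and relays C8 to C7 and C6 before O6 expels methanol.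

**Step 12**
Reactants: 19 cis-lactone vinyl iodide
Product: 21 iodo aldehyde (C3 aldehyde, C4 vinyl iodide), via secondary ozonide 20 (not isolated)
Conditions: O3 (1 equiv, Sudan Red end point), CH2Cl2/pyridine, −78 °C; then Me2S, −78 °C to rt
Reagents that add atoms: ozone [O-][O+]=O
Why: In the ozonolysis the electron-rich trisubstituted alkene is cleaved well before the electron-poor acrylate methylene and the iodoalkene, which unmasks the C3 aldehyde.

**Step 13**
Reactants: 21 iodo aldehyde
Product: 22 macrocyclic C3 allylic alcohol (6S,7R,8R,10R,2'R; both C3 epimers)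
Conditions: CrCl2 (excess), NiCl2 (cat.), DMSO/THF, slow addition to about 2 mM, rt
Reagents that add atoms: none
Why: Nickel(0) inserts into the C4–I bond with retention, the alkenyl group is passed to chromium(III), and the alkenylchromium adds to the C3 aldehyde to form the C3–C4 bond and a chromium alkoxide that is hydrolysed on work-up. The closest known reaction type is the Nozaki–Hiyama–Kishi macrocyclisation of iodoalkenyl aldehydes to ten-membered germacranolide carbocycles. The only ring closed is the ten-membered carbocycle, by exo attack on the carbonyl (10-exo-trig), and it is the last ring because the lactone is already present. The single new stereocentre, C3, is not controlled and is erased by the oxidation in step 14, whereas C6, C7, C8 and C10 are not involved. The step needs chemoselectivity for the aldehyde over the lactone, the C8 ester and the acrylate, which the low basicity and oxophilicity of alkenylchromium secure. It also needs cyclisation to win over oligomerisation, which the high dilution and the cis-lactone hinge that places C5 and C8 on the same face secure.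

**Step 14**
Reactants: 22 macrocyclic C3 allylic alcohol
Product: 23 bis-silylated enone (15-O-TBS, 10-O-TES ether of the target)
Conditions: Dess–Martin periodinane, NaHCO3, CH2Cl2, 0 °C
Reagents that add atoms: none
Why: The Dess–Martin oxidation converges both C3 epimers on the (Z)-enone under neutral conditions that spare the γ-acyloxy enone and the methylene lactone.

**Step 15**
Reactants: 23 bis-silylated enone
Product: 24 target CNP0130221.1
Conditions: HF·pyridine, pyridine/THF, 0 °C to rt
Reagents that add atoms: none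
Why: Fluoride-mediated desilylation under buffered acidic conditions removes the primary TBS and the tertiary TES ether in one operation without ester cleavage, acyl migration or conjugate addition.

**Compound list**
1 | (R)-linalool, (3R)-3,7-dimethylocta-1,6-dien-3-ol | CC(C)=CCC[C@@](C)(O)C=C | starting material
2 | (R)-linalool triethylsilyl ether | CC(C)=CCC[C@@](C)(O[Si](CC)(CC)CC)C=C | intermediate
3 | B-alkyl-9-BBN adduct of 2 (boron on C8) | CC(C)=CCC[C@@](C)(O[Si](CC)(CC)CC)CCB1C2CCCC1CCC2 | intermediate
4 | (3R)-3,7-dimethyl-3-(triethylsilyloxy)oct-6-en-1-ol | CC(C)=CCC[C@@](C)(O[Si](CC)(CC)CC)CCO | intermediate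
5 | (3R)-3,7-dimethyl-3-(triethylsilyloxy)oct-6-enal | CC(C)=CCC[C@@](C)(O[Si](CC)(CC)CC)CC=O | intermediate
6 | methyl propiolate | C#CC(=O)OC | starting material
7 | methyl (4R,6R)-4-hydroxy-6,10-dimethyl-6-(triethylsilyloxy)undec-9-en-2-ynoate | CC(C)=CCC[C@@](C)(O[Si](CC)(CC)CC)C[C@@H](O)C#CC(=O)OC | intermediate
8 | cyclic sodium alkoxy(vinyl)alanate from 7 (Al on C11, O8 bound to Al) | CC(C)=CCC[C@@](C)(O[Si](CC)(CC)CC)C[C@@H]1C=C(C(=O)OC)[Al-](OCCOC)(OCCOC)O1.[Na+] | intermediate
9 | methyl (2E,4R,6R)-4-hydroxy-2-(hydroxymethyl)-6,10-dimethyl-6-(triethylsilyloxy)undeca-2,9-dienoate | CC(C)=CCC[C@@](C)(O[Si](CC)(CC)CC)C[C@@H](O)/C=C(/C(=O)OC)CO | intermediate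
10 | methyl (2Z,4R,6R)-2-(bromomethyl)-4-hydroxy-6,10-dimethyl-6-(triethylsilyloxy)undeca-2,9-dienoate | CC(C)=CCC[C@@](C)(O[Si](CC)(CC)CC)C[C@@H](O)/C=C(/C(=O)OC)CBr | intermediate
11 | (R)-2-methylbutanoic acid | OC(=O)[C@H](C)CC | starting material
12 | methyl (2Z,4R,6R)-2-(bromomethyl)-6,10-dimethyl-4-[(2R)-2-methylbutanoyloxy]-6-(triethylsilyloxy)undeca-2,9-dienoate | CC(C)=CCC[C@@](C)(O[Si](CC)(CC)CC)C[C@@H](OC(=O)[C@H](C)CC)/C=C(/C(=O)OC)CBr | intermediate
13 | but-2-yne-1,4-diol | OCC#CCO | starting material
14 | 4-(tert-butyldimethylsilyloxy)but-2-yn-1-ol | OCC#CCO[Si](C)(C)C(C)(C)C | intermediate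
15 | cyclic sodium alkoxy(vinyl)alanate from 14 (Al on C4) | [Na+].COCCO[Al-]1(OCCOC)OCC=C1CO[Si](C)(C)C(C)(C)C | intermediate
16 | (Z)-4-(tert-butyldimethylsilyloxy)-3-iodobut-2-en-1-ol | OC/C=C(/CO[Si](C)(C)C(C)(C)C)I | intermediate
17 | (Z)-4-(tert-butyldimethylsilyloxy)-3-iodobut-2-enal | O=C/C=C(/CO[Si](C)(C)C(C)(C)C)I | intermediate
18 | open hydroxy ester: methyl 2-methylene ester with C6–OH, 6,7-syn (6R,7S,8R,10R,2'R) | CC(C)=CCC[C@@](C)(O[Si](CC)(CC)CC)C[C@@H](OC(=O)[C@H](C)CC)[C@@H](C(=C)C(=O)OC)[C@@H](O)/C=C(/CO[Si](C)(C)C(C)(C)C)I | intermediate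
19 | cis-β,γ-disubstituted α-methylene-γ-butyrolactone with the (Z)-iodoalkenyl group on C6 and the C8–C3 prenyl chain on C7 (6R,7R,8R,10R,2'R) | CC(C)=CCC[C@@](C)(O[Si](CC)(CC)CC)C[C@@H](OC(=O)[C@H](C)CC)[C@H]1C(=C)C(=O)O[C@H]1/C=C(/CO[Si](C)(C)C(C)(C)C)I | intermediate
20 | secondary ozonide (1,2,4-trioxolane) of the prenyl alkene of 19 | CC1(C)OOC(CC[C@@](C)(O[Si](CC)(CC)CC)C[C@@H](OC(=O)[C@H](C)CC)[C@H]2C(=C)C(=O)O[C@H]2/C=C(/CO[Si](C)(C)C(C)(C)C)I)O1 | intermediate
21 | iodo aldehyde: 19 with the prenyl end cut to the C3 aldehyde (6R,7R,8R,10R,2'R) | O=CCC[C@@](C)(O[Si](CC)(CC)CC)C[C@@H](OC(=O)[C@H](C)CC)[C@H]1C(=C)C(=O)O[C@H]1/C=C(/CO[Si](C)(C)C(C)(C)C)I | intermediate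
22 | ten-membered (4Z)-3-hydroxy germacranolide, 15-O-TBS, 10-O-TES, C3 epimers (6S,7R,8R,10R,2'R) | C=C1C(=O)O[C@H]2/C=C(/CO[Si](C)(C)C(C)(C)C)C(O)CC[C@@](C)(O[Si](CC)(CC)CC)C[C@@H](OC(=O)[C@H](C)CC)[C@@H]12 | intermediate
23 | ten-membered (4Z)-3-oxo germacranolide, 15-O-TBS, 10-O-TES (6S,7R,8R,10R,2'R) | C=C1C(=O)O[C@H]2/C=C(/CO[Si](C)(C)C(C)(C)C)C(=O)CC[C@@](C)(O[Si](CC)(CC)CC)C[C@@H](OC(=O)[C@H](C)CC)[C@@H]12 | intermediate
24 | CNP0130221.1 (4Z,6S,7R,8R,10R,2'R) | C=C1C(=O)O[C@H]2/C=C(/CO)C(=O)CC[C@@](C)(O)C[C@@H](OC(=O)[C@H](C)CC)[C@@H]12 | target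

**Count.** Total steps: 15. Longest linear sequence: 12 (steps 1–7 and 11–15).

**Steps most likely to fail**

Step 13. Oligomerisation, or reduction of the C–I bond before the strained ring closes, may outrun cyclisation. The fallback closes the ring at C4=C5 by metathesis instead. It sets out from 12.
- Bromide 12 is coupled with acrolein under the conditions of step 11 to give the γ-vinyl cis-lactone F1.
- Selective ozonolysis of the prenyl alkene of F1 gives the C3 aldehyde F2.
- An intermolecular Nozaki–Hiyama–Kishi addition of 2-bromoallyl tert-butyldimethylsilyl ether to F2 gives the allylic alcohol F3.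
- Dess–Martin oxidation of F3 gives the 2-(silyloxymethyl) vinyl ketone F4.
- Ring-closing metathesis of F4 with a Hoveyda–Grubbs second-generation catalyst in hot dilute toluene joins C4 and C5, with the ring size enforcing the Z alkene. The route is rejoined at 23.

Step 11. Reductive 1,4-elimination of the C8 acyloxy group from the allylindium, or poor facial selectivity at C7, may erode the coupling. The fallback replaces the reducing metal by boron. It sets out from 12, which is borylated (B2pin2, Pd2(dba)3, toluene) to the allylboronate F5. Thermal or Sc(OTf)3-promoted allylboration of 17 through the closed chair, followed by acid lactonisation, rejoins the route at 19.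

Step 5. Sluggish capture of the ester-bearing vinylalanate by formaldehyde may leave only protonated enoate. The fallback sets out from 7. The alanate is quenched with N-iodosuccinimide to give the α-iodo enoate F6, and a Stille coupling with (tributylstannyl)methanol and Pd(PPh3)4 installs C13. The route is rejoined at 9.

**Further compounds**
F1 | step 13 | γ-vinyl cis-lactone (19 with vinyl in place of the iodoalkenyl group) | CC(C)=CCC[C@@](C)(O[Si](CC)(CC)CC)C[C@@H](OC(=O)[C@H](C)CC)[C@H]1C(=C)C(=O)O[C@H]1C=C
F2 | step 13 | C3 aldehyde of the γ-vinyl cis-lactone | O=CCC[C@@](C)(O[Si](CC)(CC)CC)C[C@@H](OC(=O)[C@H](C)CC)[C@H]1C(=C)C(=O)O[C@H]1C=C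
F3 | step 13 | C3 allylic alcohol bearing the 2-(silyloxymethyl)vinyl group (C3 epimers) | C=C(CO[Si](C)(C)C(C)(C)C)C(O)CC[C@@](C)(O[Si](CC)(CC)CC)C[C@@H](OC(=O)[C@H](C)CC)[C@H]1C(=C)C(=O)O[C@H]1C=C
F4 | step 13 | 2-(silyloxymethyl) vinyl ketone, open metathesis precursor | C=C(CO[Si](C)(C)C(C)(C)C)C(=O)CC[C@@](C)(O[Si](CC)(CC)CC)C[C@@H](OC(=O)[C@H](C)CC)[C@H]1C(=C)C(=O)O[C@H]1C=C
F5 | step 11 | (E)-2-(pinacolboryl-methyl) enoate (allylboronate from 12) | CC(C)=CCC[C@@](C)(O[Si](CC)(CC)CC)C[C@@H](OC(=O)[C@H](C)CC)/C=C(/C(=O)OC)CB1OC(C)(C)C(C)(C)O1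
F6 | step 5 | methyl (4R,6R)-4-hydroxy-2-iodo enoate, iodine cis to C8 | CC(C)=CCC[C@@](C)(O[Si](CC)(CC)CC)C[C@@H](O)/C=C(/C(=O)OC)I
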